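**Retrosynthetic overview**
1. Target ⇐ OH-directed epoxidation of C3=C4 and 1,2-reduction of C2=O ⇐ cis-α′-acyloxy enone 20 ⇐ inversion at C1 with (R)-2-methylbutanoic acid ⇐ trans-ketol 18 ⇐ enone 15.
2. 15 ⇐ angeloylation of C8–OH; side-chain oxirane by displacement of a C10 sulfonate ⇐ anti-triol 10 ⇐ 1,3-anti reduction of β-hydroxy enone 9 ⇐ allylic oxidation of 7.
3. 7 ⇐ key C8–C9 bond: electroreductive Ni coupling of 10-chlorocarvone 2 (from (R)-carvone) with iodo-diol 6 (from (S)-glycerate acetonide).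
4. Stereocentres: C6 from carvone, C10 from the glycerate, C2′ of the butanoate bought; C8 set by C10; C1, C2, C3, C4 set by C6 and by each other.
5. Ring order: the carbocycle is bought; the side-chain oxirane is closed in step 8, the ring oxirane last in step 13.

Assumption: (R)-carvone, methyl (S)-glycerate acetonide, angelic acid and (R)-2-methylbutanoic acid are bought; locants follow bisabolane numbering (ring C1–C6, C6 carries the chain C7(=C14)–C8–C9–C10–C11).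

**Step 1**
Reactants: 1 (R)-carvone
Product: 2 (5R)-5-(3-chloroprop-1-en-2-yl)-2-methylcyclohex-2-en-1-one
Conditions: Ca(OCl)2, CO2 (dry ice), CH2Cl2/H2O, 0 °C
Reagents that add atoms: calcium hypochlorite, [Ca+2].[O-]Cl.[O-]Cl
Why: Ene-type allylic chlorination by HOCl attacks only the electron-rich isopropenyl group (the enone C=C is deactivated) and does not touch the stereocentre.

**Step 2**
Reactants: 3 methyl (4S)-2,2-dimethyl-1,3-dioxolane-4-carboxylate
Product: 5 (2S)-3-methylbutane-1,2,3-triol, via dioxolanyl carbinol 4 (not isolated)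
Conditions: MeMgBr (2.4 equiv), THF, 0 °C → rt; then 1 M HCl, MeOH, rt
Reagents that add atoms: methylmagnesium bromide, C[Mg]Br
Why: Double Grignard addition to the ester builds the C11 carbinol without touching the adjacent stereocentre, and acid acetal hydrolysis frees the triol.

**Step 3**
Reactants: 5 (2S)-3-methylbutane-1,2,3-triol
Product: 6 (2R)-1-iodo-3-methylbutane-2,3-diol
Conditions: I2, PPh3, imidazole, THF/MeCN, 0 °C
Reagents that add atoms: iodine, II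
Why: Appel iodination is selective for the primary hydroxyl; the stereocentre is untouched (the descriptor changes only through CIP priority).

**Step 4**
Reactants: 2 (5R)-5-(3-chloroprop-1-en-2-yl)-2-methylcyclohex-2-en-1-one; 6 (2R)-1-iodo-3-methylbutane-2,3-diol
Product: 7 (5R)-5-[(5S)-5,6-dihydroxy-6-methylhept-1-en-2-yl]-2-methylcyclohex-2-en-1-one
Conditions: NiBr2·glyme (10 mol%), dtbbpy (10 mol%), NaI (25 mol%), DMA, Zn(+)|RVC(−), undivided cell, 3 mA cm−2, 2.2 F mol−1, rt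
Reagents that add atoms: none
Why: Proposed new method: electroreductive Ni-catalysed sp3–sp3 cross-electrophile coupling of an allylic chloride with an unprotected β,γ-dihydroxyalkyl iodide — cathodically formed Ni(0) adds to 2 to give a (π-allyl)Ni(II) species, Ni(I) abstracts iodine from 6 to give a primary β-hydroxyalkyl radical (no β-scission, C10 untouched), radical capture gives Ni(III)(allyl)(alkyl) and C–C reductive elimination should outrun β-OH elimination; both allyl termini are CH2 so only one regioisomer can form, and the working potential (about −1.2 V vs Ag/AgCl) stays short of enone reduction; the closest known reaction types are Zn/Mn-driven Ni reductive allyl–alkyl coupling, Ni/iodide coupling of epoxides through iodohydrins and electroreductive Ni aryl–alkyl coupling.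

**Step 5**
Reactants: 7 (5R)-5-[(5S)-5,6-dihydroxy-6-methylhept-1-en-2-yl]-2-methylcyclohex-2-en-1-one
Product: 8 (5R)-2-methyl-5-[(3RS,5S)-3,5,6-trihydroxy-6-methylhept-1-en-2-yl]cyclohex-2-en-1-one
Conditions: SeO2 (0.5 equiv), t-BuOOH (3 equiv), CH2Cl2, 0 °C → rt
Reagents that add atoms: selenium dioxide, O=[Se]=O; tert-butyl hydroperoxide, CC(C)(C)OO
Why: SeO2 allylic hydroxylation (ene reaction then [2,3]-sigmatropic shift) oxidises the CH2 next to the 1,1-disubstituted alkene and restores the exocyclic methylene; C8 forms unselectively and is corrected in steps 6 and 7.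

**Step 6**
Reactants: 8 (5R)-2-methyl-5-[(3RS,5S)-3,5,6-trihydroxy-6-methylhept-1-en-2-yl]cyclohex-2-en-1-one
Product: 9 (5R)-5-[(5S)-5,6-dihydroxy-6-methyl-3-oxohept-1-en-2-yl]-2-methylcyclohex-2-en-1-one
Conditions: activated MnO2 (20 equiv), CH2Cl2, rt; use at once
Reagents that add atoms: none
Why: MnO2 oxidises only the allylic C8 alcohol, converging both epimers to the α-methylene ketone and leaving the non-allylic C10 and C11 hydroxyls alone.

**Step 7**
Reactants: 9 (5R)-5-[(5S)-5,6-dihydroxy-6-methyl-3-oxohept-1-en-2-yl]-2-methylcyclohex-2-en-1-one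
Product: 10 (5R)-2-methyl-5-[(3S,5S)-3,5,6-trihydroxy-6-methylhept-1-en-2-yl]cyclohex-2-en-1-one
Conditions: Me4NBH(OAc)3 (5 equiv), MeCN/AcOH 1:1, −30 °C
Reagents that add atoms: none
Why: Evans–Saksena reduction: the C10 alkoxide binds boron and delivers hydride to C8 through a chair transition state, giving the 1,3-anti diol (8S); the ring enone has no directing hydroxyl and is not reduced.

**Step 8**
Reactants: 10 (5R)-2-methyl-5-[(3S,5S)-3,5,6-trihydroxy-6-methylhept-1-en-2-yl]cyclohex-2-en-1-one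
Product: 12 (5R)-5-{(3S)-4-[(2R)-3,3-dimethyloxiran-2-yl]-3-hydroxybut-1-en-2-yl}-2-methylcyclohex-2-en-1-one, via C10 tosylate 11 (not isolated)
Conditions: Bu2SnO (20 mol%), TsCl (1.2 equiv), Et3N, CH2Cl2, rt; then K2CO3, MeOH, 0 °C; keep the product free of acid
Reagents that add atoms: 4-toluenesulfonyl chloride, Cc1ccc(cc1)S(Cl)(=O)=O (its atoms stay in 11 only)
Why: Tin-acetal-mediated sulfonylation activates only the secondary oxygen of the 1,2-diol, and the tertiary alkoxide then displaces the tosylate (intramolecular Williamson closure) with inversion at C10 to give the (R)-oxirane.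

**Step 9**
Reactants: 12 (5R)-5-{(3S)-4-[(2R)-3,3-dimethyloxiran-2-yl]-3-hydroxybut-1-en-2-yl}-2-methylcyclohex-2-en-1-one; 13 angelic acid
Product: 15 (2S)-1-[(2R)-3,3-dimethyloxiran-2-yl]-3-[(1R)-4-methyl-5-oxocyclohex-3-en-1-yl]but-3-en-2-yl (2Z)-2-methylbut-2-enoate, via mixed anhydride 14 (not isolated)
Conditions: 13, 2,4,6-trichlorobenzoyl chloride, Et3N, toluene, rt; then 12, 75 °C
Reagents that add atoms: 2,4,6-trichlorobenzoyl chloride, O=C(Cl)c1c(Cl)cc(Cl)cc1Cl (its atoms stay in 14 only)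
Why: Yamaguchi-type mixed-anhydride esterification without DMAP acylates the only free hydroxyl (C8) with retention and avoids angelate-to-tiglate isomerisation.

**Step 10**
Reactants: 15 (2S)-1-[(2R)-3,3-dimethyloxiran-2-yl]-3-[(1R)-4-methyl-5-oxocyclohex-3-en-1-yl]but-3-en-2-yl (2Z)-2-methylbut-2-enoate
Product: 18 (2S)-1-[(2R)-3,3-dimethyloxiran-2-yl]-3-[(1S,6S)-6-hydroxy-4-methyl-5-oxocyclohex-3-en-1-yl]but-3-en-2-yl (2Z)-2-methylbut-2-enoate, via silyl dienol ether 16 (not isolated), via silyloxy ketone 17 (not isolated)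
Conditions: LiHMDS (1.05 equiv), TMSCl, THF, −78 °C; DMDO, acetone/CH2Cl2, −78 → −40 °C; citric acid, MeOH, 0 °C
Reagents that add atoms: dimethyldioxirane, CC1(C)OO1; chlorotrimethylsilane, C[Si](C)(C)Cl (Si stays in 16 and 17 only)
Why: Rubottom oxidation: kinetic α′-enolisation gives the 2-silyloxydiene, DMDO attacks the electron-rich enol ether on the face anti to the neighbouring C6 side chain, and silyl migration then methanolysis give the trans ketol (C1–OH trans to the side chain).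

**Step 11**
Reactants: 18 (2S)-1-[(2R)-3,3-dimethyloxiran-2-yl]-3-[(1S,6S)-6-hydroxy-4-methyl-5-oxocyclohex-3-en-1-yl]but-3-en-2-yl (2Z)-2-methylbut-2-enoate; 19 (2R)-2-methylbutanoic acid
Product: 20 (1R,6S)-6-{(3S)-4-[(2R)-3,3-dimethyloxiran-2-yl]-3-[(2Z)-2-methylbut-2-enoyloxy]but-1-en-2-yl}-3-methyl-2-oxocyclohex-3-en-1-yl (2R)-2-methylbutanoate
Conditions: PPh3, DIAD, toluene, 0 °C → rt; carry on directly
Reagents that add atoms: none
Why: Mitsunobu esterification of the α-ketol is an SN2 displacement with inversion at C1, which puts the butanoate cis to the side chain; the acid stereocentre is not involved.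

**Step 12**
Reactants: 20 (1R,6S)-6-{(3S)-4-[(2R)-3,3-dimethyloxiran-2-yl]-3-[(2Z)-2-methylbut-2-enoyloxy]but-1-en-2-yl}-3-methyl-2-oxocyclohex-3-en-1-yl (2R)-2-methylbutanoate
Product: 21 (1R,2S,6S)-6-{(3S)-4-[(2R)-3,3-dimethyloxiran-2-yl]-3-[(2Z)-2-methylbut-2-enoyloxy]but-1-en-2-yl}-2-hydroxy-3-methylcyclohex-3-en-1-yl (2R)-2-methylbutanoate
Conditions: NaBH4, CeCl3·7H2O, MeOH, −78 °C; AcOH quench at −78 °C
Reagents that add atoms: none
Why: Luche 1,2-reduction: hydride adds axially from the face opposite the axial C1 acyloxy group (as in carvone to cis-carveol), so the C2 hydroxyl ends cis to C1–O and to the side chain; the cold quench prevents acyl migration.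

**Step 13**
Reactants: 21 (1R,2S,6S)-6-{(3S)-4-[(2R)-3,3-dimethyloxiran-2-yl]-3-[(2Z)-2-methylbut-2-enoyloxy]but-1-en-2-yl}-2-hydroxy-3-methylcyclohex-3-en-1-yl (2R)-2-methylbutanoate
Product: 22 (1R,2R,3R,4S,6S)-4-{(3S)-4-[(2R)-3,3-dimethyloxiran-2-yl]-3-[(2Z)-2-methylbut-2-enoyloxy]but-1-en-2-yl}-2-hydroxy-1-methyl-7-oxabicyclo[4.1.0]heptan-3-yl (2R)-2-methylbutanoate
Conditions: VO(acac)2 (5 mol%), t-BuOOH (1.5 equiv), CH2Cl2, 0 °C → rt
Reagents that add atoms: tert-butyl hydroperoxide, CC(C)(C)OO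
Why: Vanadium-catalysed hydroxyl-directed epoxidation delivers oxygen to C3=C4 syn to the C2 hydroxyl; the 1,1-disubstituted alkene and the angelate alkene have no directing hydroxyl and stay intact.

**Compound list**
1 | (R)-carvone, (5R)-2-methyl-5-(prop-1-en-2-yl)cyclohex-2-en-1-one | C=C(C)[C@@H]1CC=C(C)C(=O)C1 | starting material
2 | (5R)-5-(3-chloroprop-1-en-2-yl)-2-methylcyclohex-2-en-1-one | C=C(CCl)[C@@H]1CC=C(C)C(=O)C1 | intermediate
3 | methyl (4S)-2,2-dimethyl-1,3-dioxolane-4-carboxylate | COC(=O)[C@@H]1COC(C)(C)O1 | starting material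
4 | 2-[(4S)-2,2-dimethyl-1,3-dioxolan-4-yl]propan-2-ol | CC(C)(O)[C@@H]1COC(C)(C)O1 | intermediate
5 | (2S)-3-methylbutane-1,2,3-triol | CC(C)(O)[C@@H](O)CO | intermediate
6 | (2R)-1-iodo-3-methylbutane-2,3-diol | CC(C)(O)[C@@H](O)CI | intermediate
7 | (5R)-5-[(5S)-5,6-dihydroxy-6-methylhept-1-en-2-yl]-2-methylcyclohex-2-en-1-one | C=C(CC[C@H](O)C(C)(C)O)[C@@H]1CC=C(C)C(=O)C1 | intermediate
8 | (5R)-2-methyl-5-[(3RS,5S)-3,5,6-trihydroxy-6-methylhept-1-en-2-yl]cyclohex-2-en-1-one | C=C(C(O)C[C@H](O)C(C)(C)O)[C@@H]1CC=C(C)C(=O)C1 | intermediate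
9 | (5R)-5-[(5S)-5,6-dihydroxy-6-methyl-3-oxohept-1-en-2-yl]-2-methylcyclohex-2-en-1-one | C=C(C(=O)C[C@H](O)C(C)(C)O)[C@@H]1CC=C(C)C(=O)C1 | intermediate
10 | (5R)-2-methyl-5-[(3S,5S)-3,5,6-trihydroxy-6-methylhept-1-en-2-yl]cyclohex-2-en-1-one | C=C([C@@H](O)C[C@H](O)C(C)(C)O)[C@@H]1CC=C(C)C(=O)C1 | intermediate
11 | (3S,5S)-3,6-dihydroxy-6-methyl-2-[(1R)-4-methyl-5-oxocyclohex-3-en-1-yl]hept-1-en-5-yl 4-methylbenzenesulfonate | C=C([C@@H](O)C[C@H](OS(=O)(=O)c1ccc(C)cc1)C(C)(C)O)[C@@H]1CC=C(C)C(=O)C1 | intermediate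
12 | (5R)-5-{(3S)-4-[(2R)-3,3-dimethyloxiran-2-yl]-3-hydroxybut-1-en-2-yl}-2-methylcyclohex-2-en-1-one | C=C([C@@H](O)C[C@H]1OC1(C)C)[C@@H]1CC=C(C)C(=O)C1 | intermediate
13 | angelic acid, (2Z)-2-methylbut-2-enoic acid | C/C=C(/C)C(=O)O | starting material
14 | (2Z)-2-methylbut-2-enoic 2,4,6-trichlorobenzoic anhydride | C/C=C(/C)C(=O)OC(=O)c1c(Cl)cc(Cl)cc1Cl | intermediate
15 | (2S)-1-[(2R)-3,3-dimethyloxiran-2-yl]-3-[(1R)-4-methyl-5-oxocyclohex-3-en-1-yl]but-3-en-2-yl (2Z)-2-methylbut-2-enoate | C=C([C@H](C[C@H]1OC1(C)C)OC(=O)/C(C)=C\C)[C@@H]1CC=C(C)C(=O)C1 | intermediate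
16 | (2S)-1-[(2R)-3,3-dimethyloxiran-2-yl]-3-[(1R)-4-methyl-5-(trimethylsilyloxy)cyclohexa-3,5-dien-1-yl]but-3-en-2-yl (2Z)-2-methylbut-2-enoate | C=C([C@H](C[C@H]1OC1(C)C)OC(=O)/C(C)=C\C)[C@@H]1CC=C(C)C(O[Si](C)(C)C)=C1 | intermediate
17 | (2S)-1-[(2R)-3,3-dimethyloxiran-2-yl]-3-[(1S,6S)-4-methyl-5-oxo-6-(trimethylsilyloxy)cyclohex-3-en-1-yl]but-3-en-2-yl (2Z)-2-methylbut-2-enoate | C=C([C@H](C[C@H]1OC1(C)C)OC(=O)/C(C)=C\C)[C@@H]1CC=C(C)C(=O)[C@H]1O[Si](C)(C)C | intermediate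
18 | (2S)-1-[(2R)-3,3-dimethyloxiran-2-yl]-3-[(1S,6S)-6-hydroxy-4-methyl-5-oxocyclohex-3-en-1-yl]but-3-en-2-yl (2Z)-2-methylbut-2-enoate | C=C([C@H](C[C@H]1OC1(C)C)OC(=O)/C(C)=C\C)[C@@H]1CC=C(C)C(=O)[C@H]1O | intermediate
19 | (2R)-2-methylbutanoic acid | CC[C@@H](C)C(=O)O | starting material
20 | (1R,6S)-6-{(3S)-4-[(2R)-3,3-dimethyloxiran-2-yl]-3-[(2Z)-2-methylbut-2-enoyloxy]but-1-en-2-yl}-3-methyl-2-oxocyclohex-3-en-1-yl (2R)-2-methylbutanoate | C=C([C@H](C[C@H]1OC1(C)C)OC(=O)/C(C)=C\C)[C@@H]1CC=C(C)C(=O)[C@@H]1OC(=O)[C@H](C)CC | intermediate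
21 | (1R,2S,6S)-6-{(3S)-4-[(2R)-3,3-dimethyloxiran-2-yl]-3-[(2Z)-2-methylbut-2-enoyloxy]but-1-en-2-yl}-2-hydroxy-3-methylcyclohex-3-en-1-yl (2R)-2-methylbutanoate | C=C([C@H](C[C@H]1OC1(C)C)OC(=O)/C(C)=C\C)[C@@H]1CC=C(C)[C@H](O)[C@@H]1OC(=O)[C@H](C)CC | intermediate
22 | (1R,2R,3R,4S,6S)-4-{(3S)-4-[(2R)-3,3-dimethyloxiran-2-yl]-3-[(2Z)-2-methylbut-2-enoyloxy]but-1-en-2-yl}-2-hydroxy-1-methyl-7-oxabicyclo[4.1.0]heptan-3-yl (2R)-2-methylbutanoate | C=C([C@H](C[C@H]1OC1(C)C)OC(=O)/C(C)=C\C)[C@@H]1C[C@@H]2O[C@]2(C)[C@H](O)[C@@H]1OC(=O)[C@H](C)CC | target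

**Totals and risks**
Total step count: 13. Longest linear sequence: 12 steps (3 → 22, steps 2–13); from carvone it is 11.

Most likely to fail, first: step 4, the new electroreductive coupling. The alkyl radical may add to the enone, the allyl partner may homocouple, or the β-hydroxyalkyl nickel species may eliminate. The fallback uses known chemistry and sets out from 6 and 1. Iodo-diol 6 is treated with vinylmagnesium bromide and catalytic CuI (THF, −30 → 0 °C; epoxide formed in situ and opened at CH2) to give (3S)-2-methylhex-5-ene-2,3-diol F1. Cross-metathesis of F1 with excess carvone 1 (Hoveyda–Grubbs II, CH2Cl2, 40 °C) gives (5R)-5-[(2E,5S)-5,6-dihydroxy-6-methylhept-2-en-2-yl]-2-methylcyclohex-2-en-1-one F2. Schenck ene photo-oxygenation of F2 (O2, tetraphenylporphyrin, visible light, CH2Cl2, 0 °C) puts oxygen on C8 and shifts the double bond to C7=C14, giving (5R)-5-[(3RS,5S)-3-hydroperoxy-5,6-dihydroxy-6-methylhept-1-en-2-yl]-2-methylcyclohex-2-en-1-one F3. Triphenylphosphine reduces F3 in the same pot, and the route is rejoined at 8.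

Second: step 8, the tin-mediated tosylation. A secondary/tertiary diol reacts slowly, the C8 hydroxyl may compete, and the free epoxy alcohol 12 is acid-sensitive. The fallback sets out from 10 and differentiates the hydroxyls by protection. 2,2-Dimethoxypropane with PPTS closes only the 1,2-diol (the anti-1,3-diol acetonide is disfavoured) to give (5R)-5-{(3S)-3-hydroxy-4-[(4S)-2,2,5,5-tetramethyl-1,3-dioxolan-4-yl]but-1-en-2-yl}-2-methylcyclohex-2-en-1-one F4. Acylation with mixed anhydride 14 gives (2S)-1-[(4S)-2,2,5,5-tetramethyl-1,3-dioxolan-4-yl]-3-[(1R)-4-methyl-5-oxocyclohex-3-en-1-yl]but-3-en-2-yl (2Z)-2-methylbut-2-enoate F5. Aqueous acetic acid at 40 °C frees (3S,5S)-5,6-dihydroxy-6-methyl-2-[(1R)-4-methyl-5-oxocyclohex-3-en-1-yl]hept-1-en-3-yl (2Z)-2-methylbut-2-enoate F6. MsCl/Et3N at −20 °C gives (3S,5S)-6-hydroxy-6-methyl-5-(methylsulfonyloxy)-2-[(1R)-4-methyl-5-oxocyclohex-3-en-1-yl]hept-1-en-3-yl (2Z)-2-methylbut-2-enoate F7. DBU in MeCN at 40 °C closes the oxirane with inversion, and the route is rejoined at 15; the free epoxy alcohol 12 never appears.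

Third: step 11, the Mitsunobu inversion. The ketol is hindered and the acid is a weak pronucleophile. The fallback sets out from 18 and replaces the redox condensation by an isolated sulfonate and a carboxylate salt. Tf2O with 2,6-lutidine (CH2Cl2, −78 °C) gives (2S)-1-[(2R)-3,3-dimethyloxiran-2-yl]-3-[(1S,6S)-4-methyl-5-oxo-6-(trifluoromethylsulfonyloxy)cyclohex-3-en-1-yl]but-3-en-2-yl (2Z)-2-methylbut-2-enoate F8. The cesium salt of 19 (Cs2CO3, 18-crown-6, toluene, 0 °C) displaces the α-keto triflate with inversion, and the route is rejoined at 20.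

**Further compounds**
F1 | step 4 | (3S)-2-methylhex-5-ene-2,3-diol | C=CC[C@H](O)C(C)(C)O
F2 | step 4 | (5R)-5-[(2E,5S)-5,6-dihydroxy-6-methylhept-2-en-2-yl]-2-methylcyclohex-2-en-1-one | C/C(=C\C[C@H](O)C(C)(C)O)[C@@H]1CC=C(C)C(=O)C1
F3 | step 4 | (5R)-5-[(3RS,5S)-3-hydroperoxy-5,6-dihydroxy-6-methylhept-1-en-2-yl]-2-methylcyclohex-2-en-1-one | C=C(C(OO)C[C@H](O)C(C)(C)O)[C@@H]1CC=C(C)C(=O)C1
F4 | step 8 | (5R)-5-{(3S)-3-hydroxy-4-[(4S)-2,2,5,5-tetramethyl-1,3-dioxolan-4-yl]but-1-en-2-yl}-2-methylcyclohex-2-en-1-one | C=C([C@@H](O)C[C@@H]1OC(C)(C)OC1(C)C)[C@@H]1CC=C(C)C(=O)C1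
F5 | step 8 | (2S)-1-[(4S)-2,2,5,5-tetramethyl-1,3-dioxolan-4-yl]-3-[(1R)-4-methyl-5-oxocyclohex-3-en-1-yl]but-3-en-2-yl (2Z)-2-methylbut-2-enoate | C=C([C@H](C[C@@H]1OC(C)(C)OC1(C)C)OC(=O)/C(C)=C\C)[C@@H]1CC=C(C)C(=O)C1
F6 | step 8 | (3S,5S)-5,6-dihydroxy-6-methyl-2-[(1R)-4-methyl-5-oxocyclohex-3-en-1-yl]hept-1-en-3-yl (2Z)-2-methylbut-2-enoate | C=C([C@H](C[C@H](O)C(C)(C)O)OC(=O)/C(C)=C\C)[C@@H]1CC=C(C)C(=O)C1
F7 | step 8 | (3S,5S)-6-hydroxy-6-methyl-5-(methylsulfonyloxy)-2-[(1R)-4-methyl-5-oxocyclohex-3-en-1-yl]hept-1-en-3-yl (2Z)-2-methylbut-2-enoate | C=C([C@H](C[C@H](OS(C)(=O)=O)C(C)(C)O)OC(=O)/C(C)=C\C)[C@@H]1CC=C(C)C(=O)C1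
F8 | step 11 | (2S)-1-[(2R)-3,3-dimethyloxiran-2-yl]-3-[(1S,6S)-4-methyl-5-oxo-6-(trifluoromethylsulfonyloxy)cyclohex-3-en-1-yl]but-3-en-2-yl (2Z)-2-methylbut-2-enoate | C=C([C@H](C[C@H]1OC1(C)C)OC(=O)/C(C)=C\C)[C@@H]1CC=C(C)C(=O)[C@H]1OS(=O)(=O)C(F)(F)F
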